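**Assumptions (one line each)**
- The target's 5–7 ring fusion is trans (H‑a and the angular methyl on opposite faces), as encoded in the SMILES.
- Step 1 uses (S)‑Me‑CBS, which by analogy with aryl methyl ketones should give the (R)‑alcohol (sp² side taken as the large group).
- The aldol carbinol centre (C‑i) forms as an epimeric mixture. It is carried through Steps 7–12 and converges at Step 13.
- Ring carbons are labelled a (ring‑fusion CH), b (quaternary C–Me), q (C(OH)iPr), i (CH–OAr), f (CH–OH), g (C=CH2).

## Retrosynthetic overview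
1. Ferugin comes from late acylation of the C‑i alcohol. The C‑f ketone serves as a masked alcohol, and C‑i is set by a hydroxyl‑directed reduction of an i‑ketone, so the aldol C‑i epimers converge.
2. The key disconnection is the seven‑membered ring, closed by a Parham‑type cycloacylation of a vinyllithium onto a tertiary amide. This forms the g–f bond and gives the exocyclic methylene and the f‑oxygen together.
3. The cyclopentane is built first, so the trans fusion comes from pre‑set stereocentres. The a–i bond is made by aldol anti to the larger b‑substituent, and the tertiary carbinol by iPr addition anti to the a‑substituent.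
4. The quaternary centre b comes from CBS reduction of 3‑methylcyclopentenone followed by Eschenmoser–Claisen chirality transfer. Ring order: cyclopentane (Steps 1–10), then cycloheptane (Step 11).

## Route

**Step 1**
Reactants: 1 (3‑methylcyclopent‑2‑en‑1‑one)
Product: 2 ((1R)‑3‑methylcyclopent‑2‑en‑1‑ol)
Conditions: (S)‑Me‑CBS (10 mol%), BH3·SMe2, THF, −20 °C
Reagents that add atoms: none
Why: Corey–Itsuno reduction; the (S)‑oxazaborolidine delivers hydride to the Si face of the carbonyl, setting the only stereocentre that is later transferred to quaternary C‑b.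

**Step 2**
Reactants: 2; 3 (N,N‑dimethylacetamide dimethyl acetal)
Product: 4 (2‑[(1R)‑1‑methylcyclopent‑2‑en‑1‑yl]‑N,N‑dimethylacetamide)
Conditions: 3 (3 equiv), xylenes, 140 °C, sealed tube
Reagents that add atoms: 3, CC(OC)(OC)N(C)C (adds CH2C(=O)NMe2)
Why: Eschenmoser–Claisen [3,3] rearrangement is suprafacial, so the CH2CONMe2 group lands on C3 on the face that carried the C–O bond, converting the carbinol centre into the quaternary stereocentre b (R) with the ring methyl pushed to the opposite face.

**Step 3**
Reactants: 4
Product: 5 (2‑(3‑hydroxy‑1‑methylcyclopentyl)‑N,N‑dimethylacetamide, carbinol epimers, quaternary centre as in 4)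
Conditions: 9‑BBN (1.2 equiv), THF, 25 °C; then NaBO3·4H2O, THF/H2O
Reagents that add atoms: H2O2 from NaBO3, OO (supplies OH)
Why: Hydroboration–oxidation; bulky 9‑BBN places boron on the alkene carbon remote from the quaternary centre, and the new carbinol stereocentre is destroyed in Step 4.

**Step 4**
Reactants: 5
Product: 6 (2‑[(1S)‑1‑methyl‑3‑oxocyclopentyl]‑N,N‑dimethylacetamide)
Conditions: Dess–Martin periodinane, CH2Cl2, 25 °C
Reagents that add atoms: none
Why: Dess–Martin oxidation of the secondary alcohol; b is untouched.

**Step 5**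
Reactants: 6
Product: 7 (2‑[(1S)‑1‑methyl‑4‑oxocyclopent‑2‑en‑1‑yl]‑N,N‑dimethylacetamide)
Conditions: IBX·MPO (2.5 equiv), DMSO, 65 °C
Reagents that add atoms: none
Why: Nicolaou IBX dehydrogenation; only the side remote from the quaternary centre can desaturate, and the remaining α′‑CH2 (future a) becomes the only enolisable position, which fixes the regiochemistry of Step 7.

**Step 6**
Reactants: 8 (3‑bromobut‑3‑en‑1‑ol)
Product: 9 (3‑bromobut‑3‑enal)
Conditions: Dess–Martin periodinane, NaHCO3, CH2Cl2, 0 → 25 °C; use crude immediately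
Reagents that add atoms: none
Why: Dess–Martin oxidation supplies the non‑enolisable‑on‑demand aldehyde carrying the future g‑vinyl bromide.

**Step 7**
Reactants: 7; 9
Product: 10 (5‑(3‑bromo‑1‑hydroxybut‑3‑en‑1‑yl)‑4‑methyl‑4‑(CH2CONMe2)cyclopent‑2‑en‑1‑one; C4 (S), H5 cis to the CH2CONMe2 chain, C1′ epimers)
Conditions: LDA (1.05 equiv), THF, −78 °C; then 9 (1.5 equiv), −78 °C; NH4Cl quench
Reagents that add atoms: 9, C=C(Br)CC=O
Why: Aldol addition of the α′‑dienolate; the aldehyde approaches anti to the larger CH2CONMe2 group (syn to Me), which sets H‑a trans to the methyl, the stereochemical basis of the trans ring fusion.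

**Step 8**
Reactants: 10; 11 (TESOTf)
Product: 12 (C‑1′ triethylsilyl ether of 10)
Conditions: 11 (1.5 equiv), 2,6‑lutidine, CH2Cl2, −78 °C
Reagents that add atoms: 11, CC[Si](CC)(CC)OS(=O)(=O)C(F)(F)F (adds SiEt3)
Why: Silylation under non‑basic conditions avoids E1cB elimination of the β‑oxygen and retro‑aldol, and it blocks alkoxide chelation in Step 9.

**Step 9**
Reactants: 12; 13 (iPrMgCl)
Product: 14 (tertiary allylic alcohol: q has OH down and iPr up)
Conditions: iPrMgCl·LaCl3·2LiCl (3 equiv), THF, −78 → −40 °C
Reagents that add atoms: 13, CC(C)[Mg]Cl (adds iPr)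
Why: Lanthanum‑promoted 1,2‑addition (Knochel) suppresses enolisation and reduction, and the isopropyl group enters anti to the large C5 substituent (H‑a is on the open face), giving the target carbinol configuration.

**Step 10**
Reactants: 14
Product: 15 (saturated cyclopentane, same stereocentres)
Conditions: [Ir(cod)(PCy3)(py)]PF6 (5 mol%), H2 (1 atm), CH2Cl2, 25 °C
Reagents that add atoms: none
Why: Crabtree hydrogenation directed by the tertiary allylic OH reduces the ring alkene selectively over the 1,1‑disubstituted vinyl bromide, and no new stereocentre is formed.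

**Step 11**
Reactants: 15
Product: 16 (trans‑fused bicyclic α‑methylene ketone, C‑i OTES; C‑i epimers)
Conditions: t‑BuLi (3.5 equiv), Et2O/THF 4:1 (0.01 M), −78 → −20 °C; NH4Cl quench
Reagents that add atoms: none (Br and NMe2 are lost)
Why: Proposed new method: Li–Br exchange gives the 2‑lithioalkene, which adds intramolecularly (7‑exo‑trig) to the N,N‑dimethylamide to give a stable lithium hemiaminal (the excess equivalent also deprotonates the tertiary OH), and aqueous work‑up releases the α‑methylene cycloheptanone. The closest known reaction is Parham‑type cycloacylation of organolithiums onto amides. The a‑H and b‑Me stereocentres are untouched, and the trans‑disposed chains force the trans‑fused ring.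

**Step 12**
Reactants: 16
Product: 17 (free C‑i alcohol)
Conditions: HF·pyridine, THF, 0 → 25 °C
Reagents that add atoms: none
Why: Fluoride desilylation of the secondary TES ether; the tertiary alcohol and enone are unaffected.

**Step 13**
Reactants: 17
Product: 18 (C‑i ketone; both C‑i epimers converge)
Conditions: Dess–Martin periodinane, NaHCO3, CH2Cl2, 0 °C
Reagents that add atoms: none
Why: Dess–Martin oxidation erases the uncontrolled C‑i configuration under neutral conditions that do not epimerise H‑a or cause retro‑aldol.

**Step 14**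
Reactants: 18
Product: 19 (C‑i alcohol up, f still ketone)
Conditions: Me4NBH(OAc)3 (6 equiv), MeCN/AcOH 1:1, −20 °C
Reagents that add atoms: none
Why: Evans–Saksena hydroxyl‑directed reduction; hydride is delivered intramolecularly from the q–O–B species (down face) to the β‑ketone, so the C‑i OH ends up up, cis to H‑a, as in the target.

**Step 15**
Reactants: 19; 20 (4‑acetoxybenzoyl chloride)
Product: 21 (C‑i 4‑acetoxybenzoate)
Conditions: 20 (2 equiv), Et3N, DMAP (cat.), CH2Cl2, 0 → 40 °C
Reagents that add atoms: 20, CC(=O)Oc1ccc(cc1)C(=O)Cl (adds the aroyl group)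
Why: Acylation of the secondary alcohol with retention; the tertiary OH is too hindered to react and the f‑ketone acts as the masked second hydroxyl.

**Step 16**
Reactants: 21
Product: 22 (C‑f alcohol up; aryl acetate intact)
Conditions: (R)‑Me‑CBS (20 mol%), BH3·SMe2, THF, −40 → 0 °C
Reagents that add atoms: none
Why: CBS reduction of the α‑methylene ketone is catalyst‑controlled, with (R)‑oxazaborolidine delivering hydride to the Re face (assuming the sp² carbon is the large group) to give the (S)‑allylic alcohol, which overrides the intrinsic anti‑to‑Me bias; borane leaves the esters untouched.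

**Step 17**
Reactants: 22
Product: 23 (ferugin)
Conditions: NH2NH2·AcOH (1.5 equiv), DMF, 25 °C
Reagents that add atoms: none
Why: Hydrazinolysis cleaves the labile phenolic acetate chemoselectively, leaving the alkyl aroate, the allylic alcohol and the tertiary alcohol intact, and it touches no stereocentre.

## Compound list

| # | Name | SMILES | Role |
|---|---|---|---|
| 1 | 3‑methylcyclopent‑2‑en‑1‑one | CC1=CC(=O)CC1 | starting material |
| 2 | (1R)‑3‑methylcyclopent‑2‑en‑1‑ol | CC1=C[C@H](O)CC1 | intermediate |
| 3 | N,N‑dimethylacetamide dimethyl acetal | CC(OC)(OC)N(C)C | starting material |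
| 4 | 2‑[(1R)‑1‑methylcyclopent‑2‑en‑1‑yl]‑N,N‑dimethylacetamide | CN(C)C(=O)C[C@]1(C)C=CCC1 | intermediate |
| 5 | 2‑(3‑hydroxy‑1‑methylcyclopentyl)‑N,N‑dimethylacetamide (carbinol epimers) | CN(C)C(=O)C[C@]1(C)CC(O)CC1 | intermediate |
| 6 | 2‑[(1S)‑1‑methyl‑3‑oxocyclopentyl]‑N,N‑dimethylacetamide | CN(C)C(=O)C[C@]1(C)CC(=O)CC1 | intermediate |
| 7 | 2‑[(1S)‑1‑methyl‑4‑oxocyclopent‑2‑en‑1‑yl]‑N,N‑dimethylacetamide | CN(C)C(=O)C[C@]1(C)CC(=O)C=C1 | intermediate |
| 8 | 3‑bromobut‑3‑en‑1‑ol | C=C(Br)CCO | starting material |
| 9 | 3‑bromobut‑3‑enal | C=C(Br)CC=O | intermediate |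
| 10 | aldol adduct (C‑1′ epimers) | CN(C)C(=O)C[C@]1(C)[C@@H](C(O)CC(Br)=C)C(=O)C=C1 | intermediate |
| 11 | triethylsilyl triflate | CC[Si](CC)(CC)OS(=O)(=O)C(F)(F)F | starting material |
| 12 | TES ether of 10 | CN(C)C(=O)C[C@]1(C)[C@@H](C(O[Si](CC)(CC)CC)CC(Br)=C)C(=O)C=C1 | intermediate |
| 13 | isopropylmagnesium chloride | CC(C)[Mg]Cl | starting material |
| 14 | tertiary allylic alcohol | CN(C)C(=O)C[C@]1(C)[C@@H](C(O[Si](CC)(CC)CC)CC(Br)=C)[C@](O)(C(C)C)C=C1 | intermediate |
| 15 | saturated cyclopentane | CN(C)C(=O)C[C@]1(C)[C@@H](C(O[Si](CC)(CC)CC)CC(Br)=C)[C@](O)(C(C)C)CC1 | intermediate |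
| 16 | bicyclic α‑methylene ketone, C‑i OTES | C=C1CC(O[Si](CC)(CC)CC)[C@@H]2[C@](C)(CC[C@@]2(O)C(C)C)CC1=O | intermediate |
| 17 | C‑i alcohol | C=C1CC(O)[C@@H]2[C@](C)(CC[C@@]2(O)C(C)C)CC1=O | intermediate |
| 18 | C‑i ketone | C=C1CC(=O)[C@@H]2[C@](C)(CC[C@@]2(O)C(C)C)CC1=O | intermediate |
| 19 | C‑i alcohol (up), f ketone | C=C1C[C@H](O)[C@@H]2[C@](C)(CC[C@@]2(O)C(C)C)CC1=O | intermediate |
| 20 | 4‑acetoxybenzoyl chloride | CC(=O)Oc1ccc(cc1)C(=O)Cl | starting material |
| 21 | C‑i 4‑acetoxybenzoate, f ketone | C=C1C[C@H](OC(=O)c2ccc(OC(C)=O)cc2)[C@@H]2[C@](C)(CC[C@@]2(O)C(C)C)CC1=O | intermediate |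
| 22 | C‑f alcohol, aryl acetate | C=C1C[C@H](OC(=O)c2ccc(OC(C)=O)cc2)[C@@H]2[C@](C)(CC[C@@]2(O)C(C)C)C[C@@H]1O | intermediate |
| 23 | ferugin | C=C1C[C@H](OC(=O)c2ccc(O)cc2)[C@@H]2[C@](C)(CC[C@@]2(O)C(C)C)C[C@@H]1O | target |

**Total steps:** 17. **Longest linear sequence:** 16 steps (Steps 1–5, then 7–17; Step 6 is a parallel preparation of aldehyde 9).

## Three steps most likely to fail

1. **Step 11 (Parham cycloacylation).** The seven‑membered, trans‑fused closure could be outcompeted by protonation or intermolecular attack. Fallback (different bond construction): reduce the amide to the aldehyde with Cp2Zr(H)Cl and close the ring by an intramolecular Nozaki–Hiyama–Kishi (CrCl2/NiCl2) reaction of the vinyl bromide onto that aldehyde, which gives the f‑alcohol directly and removes Step 16.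
2. **Step 7 (aldol).** The aldehyde is enolisable, and the facial selectivity at C‑a may be only moderate. Fallback: α‑formylate enone 7 (ethyl formate) to the hydroxymethylene ketone, protect it as an enol ether, and add 2,3‑dibromopropene/In (Barbier allylation) to the formyl group, then epimerise C‑a to the trans‑favoured isomer. This makes the a–i bond by allylation instead of aldol.
3. **Step 16 (CBS reduction at C‑f).** The intrinsic hydride attack is anti to the angular methyl, giving the wrong C‑f epimer, so the catalyst must overcome it. Fallback: Luche reduction to the C‑f epimer, then Mitsunobu inversion (p‑nitrobenzoic acid/DIAD/PPh3) and selective methanolysis, inverting the centre by SN2 instead of by facial control.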